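**Plan**
- Retrosynthesis: the 4a,5-diol goes back to the C4a=C5 alkene of a dienone (epoxide opening), ring B is cut at C2–C3 (alkenyl metal plus aldehyde), and the dienyl triflate is cut at C4–C4a into a bromocyclopentyl alkyne and a ring-A bromo ketone.
- Enabling feature: C3 of ring B is an sp2 carbon held between the quaternary C1′ of the cyclopentane and the C2 carbonyl, so a C3 ketone can enolise only toward C4 and its enol triflate becomes a C3 alkenyl metal that reaches an aldehyde carbon (C2) hanging from C8a.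
- Forward order: the cyclopentane is taken from commercial (1R,4S)-camphanic acid and ring A from commercial 2-methylcyclohexane-1,3-dione; alkynyl addition and Meyer–Schuster rearrangement join them, ring B closes last, then epoxidation and hydrolysis install the diol.
- Stereochemistry: C1′ comes from the chiral pool; C3′ and C8 from Corey–Bakshi–Shibata reductions followed by Appel inversion; C8a from the same desymmetrising reduction; C4a and C5 from α-face epoxidation anti to the 8a-methyl and trans-diaxial opening.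

Key step: step 16

Remark: locants C1–C8a follow the 2(1H)-naphthalenone core and primed locants the cyclopentane; the methyl epimers formed in step 11 and the carbinol epimers formed in step 12 are carried as mixtures, since both centres become trigonal by step 14.

Step 1
Reactants: 1 (1R,4S)-camphanic acid
Product: 3 (1S)-1,2,2-trimethyl-3-oxocyclopentane-1-carboxylic acid (camphononic acid), via dipotassium 3-hydroxycamphorate 2 (not isolated)
Conditions: KOH, H2O, 100 °C; KMnO4, 0 °C to rt; HCl work-up
Reagents that add atoms: potassium hydroxide, [K+].[OH-]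
Why: Hot alkali opens the bridged lactone to the tertiary α-hydroxy carboxylate 2, which permanganate cleaves by oxidative decarboxylation (a known fate of α-hydroxy acids) to the C3′ ketone, leaving the quaternary C1′ centre of the chiral pool untouched.

Step 2
Reactants: 3 (1S)-camphononic acid
Product: 4 methyl (1S)-1,2,2-trimethyl-3-oxocyclopentane-1-carboxylate
Conditions: MeI, K2CO3, DMF, rt
Reagents that add atoms: iodomethane, CI
Why: SN2 O-methylation of the hindered carboxylate masks the acid so that the borane of step 3 meets only the ketone.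

Step 3
Reactants: 4 methyl (1S)-1,2,2-trimethyl-3-oxocyclopentane-1-carboxylate
Product: 5 methyl (1S,3S)-3-hydroxy-1,2,2-trimethylcyclopentane-1-carboxylate (hydroxyl trans to the ester)
Conditions: (R)-Me-CBS (cat.), BH3·SMe2, THF, −20 °C
Reagents that add atoms: none
Why: Corey–Bakshi–Shibata reduction, in which the oxazaborolidine tells the quaternary C2′ flank (large) from the C4′ methylene (small) and delivers hydride under reagent control to give the 3S carbinol, hydroxyl trans to the ester and cis to the C1′ methyl.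

Step 4
Reactants: 5 methyl (1S,3S)-3-hydroxy-1,2,2-trimethylcyclopentane-1-carboxylate
Product: 6 (1S,3S)-3-(hydroxymethyl)-2,2,3-trimethylcyclopentan-1-ol
Conditions: LiAlH4, THF, 0 °C
Reagents that add atoms: none
Why: Hydride reduction of the neopentyl ester to the primary alcohol should proceed without touching either stereocentre.

Step 5
Reactants: 6 (1S,3S)-3-(hydroxymethyl)-2,2,3-trimethylcyclopentan-1-ol
Product: 7 (1S,3S)-3-hydroxy-1,2,2-trimethylcyclopentane-1-carbaldehyde
Conditions: TEMPO (cat.), PhI(OAc)2, CH2Cl2, rt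
Reagents that add atoms: none
Why: Oxoammonium (TEMPO) oxidation is selective for the primary carbinol over the more hindered secondary one, and the trans hydroxy aldehyde cannot close to a lactol.

Step 6
Reactants: 7 (1S,3S)-3-hydroxy-1,2,2-trimethylcyclopentane-1-carbaldehyde
Product: 8 (1S,3R)-3-ethynyl-2,2,3-trimethylcyclopentan-1-ol (hydroxyl trans to ethynyl)
Conditions: dimethyl (1-diazo-2-oxopropyl)phosphonate, K2CO3, MeOH, 0 °C to rt
Reagents that add atoms: dimethyl (1-diazo-2-oxopropyl)phosphonate, CC(=O)C(=[N+]=[N-])P(=O)(OC)OC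
Why: Ohira–Bestmann (Seyferth–Gilbert) homologation turns the non-enolisable α-quaternary aldehyde into the terminal alkyne under mild carbonate conditions that leave the free hydroxyl alone.

Step 7
Reactants: 8 (1S,3R)-3-ethynyl-2,2,3-trimethylcyclopentan-1-ol
Product: 9 (1R,3R)-3-bromo-1-ethynyl-1,2,2-trimethylcyclopentane (bromine cis to ethynyl)
Conditions: CBr4, PPh3, CH2Cl2, 0 to 40 °C
Reagents that add atoms: carbon tetrabromide, BrC(Br)(Br)Br
Why: Appel reaction in which bromide attacks the oxyphosphonium carbon from the rear (SN2, inversion), so bromine ends cis to the ethynyl group as in the target, and doing this on the alkyne rather than on ester 5 removes the carbonyl oxygen that would otherwise displace the leaving group and lactonise.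

Step 8
Reactants: 10 2-methylcyclohexane-1,3-dione
Product: 11 2-methyl-2-(prop-2-en-1-yl)cyclohexane-1,3-dione
Conditions: allyl bromide, NaOH, H2O, rt
Reagents that add atoms: allyl bromide, C=CCBr
Why: C-Allylation of the stabilised 1,3-dione enolate builds the quaternary carbon that becomes C8a, still as a prochiral centre.

Step 9
Reactants: 11 2-methyl-2-(prop-2-en-1-yl)cyclohexane-1,3-dione
Product: 12 (2R,3R)-3-hydroxy-2-methyl-2-(prop-2-en-1-yl)cyclohexan-1-one (hydroxyl cis to allyl)
Conditions: (S)-Me-CBS (cat.), catecholborane, toluene, −60 °C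
Reagents that add atoms: none
Why: Corey–Bakshi–Shibata desymmetrisation, in which the catalyst fixes the 3R carbinol (quaternary flank large, methylene small) and hydride should enter anti to the allyl group, so that one enantiotopic carbonyl is reduced and the quaternary carbon becomes 2R with hydroxyl cis to allyl.

Step 10
Reactants: 12 (2R,3R)-3-hydroxy-2-methyl-2-(prop-2-en-1-yl)cyclohexan-1-one
Product: 13 (2S,3S)-3-bromo-2-methyl-2-(prop-2-en-1-yl)cyclohexan-1-one (bromine cis to methyl)
Conditions: CBr4, PPh3, CH2Cl2, 0 °C to rt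
Reagents that add atoms: carbon tetrabromide, BrC(Br)(Br)Br
Why: Appel reaction with SN2 inversion at the carbinol carbon gives the bromide cis to the C2 methyl (the C8 configuration of the target), a substitution of the kind used on β-ketols with a quaternary α-carbon, where elimination toward the carbonyl is impossible.

Step 11
Reactants: 13 (2S,3S)-3-bromo-2-methyl-2-(prop-2-en-1-yl)cyclohexan-1-one
Product: 15 (2S,3S)-3-bromo-2,6-dimethyl-2-(prop-2-en-1-yl)cyclohexan-1-one (C6 epimers), via lithium enolate 14 (not isolated)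
Conditions: LiN(i-Pr)2, THF, −78 °C; MeI, −78 to −40 °C
Reagents that add atoms: iodomethane, CI
Why: Kinetic enolate alkylation can occur only at C6, the sole α-carbon bearing hydrogen, and the configuration of the new methyl-bearing carbon is of no consequence because it becomes trigonal in step 14.

Step 12
Reactants: 9 (1R,3R)-3-bromo-1-ethynyl-1,2,2-trimethylcyclopentane; 15 (2S,3S)-3-bromo-2,6-dimethyl-2-(prop-2-en-1-yl)cyclohexan-1-one
Product: 18 (2S,3S)-3-bromo-1-{[(1R,3R)-3-bromo-1,2,2-trimethylcyclopentyl]ethynyl}-2,6-dimethyl-2-(prop-2-en-1-yl)cyclohexan-1-ol (C1/C6 epimers), via lithium acetylide 16 (not isolated), via alkynylcerium dichloride 17 (not isolated)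
Conditions: n-BuLi, THF, −78 °C; CeCl3, −78 °C; ketone 15; AcOH, −78 °C
Reagents that add atoms: none
Why: 1,2-Addition of the weakly basic alkynylcerium reagent to the hindered, enolisable ketone joins the two fragments at C4–C4a, the carbinol configuration being irrelevant since step 13 erases it, and the cold acidic quench should keep the γ-bromo alkoxide from Grob fragmentation.

Step 13
Reactants: 18 propargylic alcohol (C1/C6 epimers)
Product: 19 (2E)-1-[(1S,3R)-3-bromo-1,2,2-trimethylcyclopentyl]-2-[(2S,3S)-3-bromo-2,6-dimethyl-2-(prop-2-en-1-yl)cyclohexylidene]ethan-1-one (C6 epimers)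
Conditions: ReOCl3(OPPh3)(SMe2) (cat.), DME, rt to 45 °C
Reagents that add atoms: none
Why: Meyer–Schuster rearrangement, in which the oxo-rhenium catalyst shifts the hydroxyl from C4a to C3 through a [3,3] shift of its rhenate ester and the allenol tautomerises to the enone, whose acyl group should settle cis to C5 and away from the quaternary C8a.

Step 14
Reactants: 19 exocyclic enone (C6 epimers)
Product: 21 (1Z)-1-[(1S,3R)-3-bromo-1,2,2-trimethylcyclopentyl]-2-[(5S,6S)-5-bromo-2,6-dimethyl-6-(prop-2-en-1-yl)cyclohex-1-en-1-yl]ethenyl trifluoromethanesulfonate, via potassium dienolate 20 (not isolated)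
Conditions: KN(SiMe3)2, THF, −78 to −30 °C; PhNTf2, −78 to 0 °C
Reagents that add atoms: N-phenylbis(trifluoromethanesulfonimide), O=S(=O)(N(c1ccccc1)S(=O)(=O)C(F)(F)F)C(F)(F)F
Why: Vinylogous enolisation can remove only the C5 hydrogen because C1′ and C8a are quaternary, the s-cis enone places oxygen cis to C4a in dienolate 20, and O-sulfonylation with the triflimide then gives the Z dienyl triflate with the bulky cyclopentyl group trans to C4a.

Step 15
Reactants: 21 Z dienyl triflate with the allyl group on C8a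
Product: 23 (1Z)-1-[(1S,3R)-3-bromo-1,2,2-trimethylcyclopentyl]-2-[(5S,6S)-5-bromo-2,6-dimethyl-6-(2-oxoethyl)cyclohex-1-en-1-yl]ethenyl trifluoromethanesulfonate (Z dienyl triflate carrying the C2 aldehyde), via vicinal diol 22 (not isolated)
Conditions: OsO4 (cat.), NaIO4, 2,6-lutidine, dioxane–H2O, rt
Reagents that add atoms: osmium tetroxide, O=[Os](=O)(=O)=O; sodium periodate, [Na+].[O-]I(=O)(=O)=O
Why: Lemieux–Johnson cleavage, in which OsO4 should dihydroxylate only the unhindered monosubstituted alkene (the tetrasubstituted ring alkene and the electron-poor enol triflate alkene are shielded and deactivated) and periodate cuts diol 22 to the aldehyde.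

Step 16
Reactants: 23 Z dienyl triflate carrying the C2 aldehyde
Product: 25 (8S,8aS)-8-bromo-3-[(1R,3R)-3-bromo-1,2,2-trimethylcyclopentyl]-5,8a-dimethyl-1,2,6,7,8,8a-hexahydronaphthalen-2-ol (ring-B dienyl alcohol; C2 epimers), via alkenylchromium dichloride 24 (not isolated)
Conditions: CrCl2 (excess), NiCl2 (cat.), degassed DMF, rt, high dilution
Reagents that add atoms: none
Why: Zerovalent nickel, generated from NiCl2 by CrCl2, undergoes oxidative addition to the C3–O bond of the triflate, the alkenyl group is passed on to trivalent chromium to give 24, and its C3 carbon then attacks the aldehyde carbon, forming C2–C3 with the C3=C4 geometry kept. The closest known reaction type is the intramolecular Nozaki–Hiyama–Kishi coupling of alkenyl triflates with aldehydes to six-membered cyclic allylic alcohols. Ring B closes in a 6-exo-trig mode, the metal-bearing C3 adding to the carbonyl of the two-carbon arm on C8a. The only new stereocentre, the C2 carbinol, is not controlled and need not be, because step 17 oxidises it. The step needs chemoselectivity for the alkenyl triflate over the two secondary alkyl bromides and a geometry that lets the metal reach the aldehyde: divalent chromium leaves unactivated secondary bromides alone at room temperature, and the Z triflate in the s-trans diene conformation holds C3 next to the C8a side chain.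

Step 17
Reactants: 25 ring-B dienyl alcohol (C2 epimers)
Product: 26 (8S,8aS)-8-bromo-3-[(1R,3R)-3-bromo-1,2,2-trimethylcyclopentyl]-5,8a-dimethyl-6,7,8,8a-tetrahydronaphthalen-2(1H)-one
Conditions: Dess–Martin periodinane, NaHCO3, CH2Cl2, 0 °C to rt
Reagents that add atoms: none
Why: Dess–Martin oxidation of the allylic alcohol under buffered conditions gives the linear dienone and removes the uncontrolled C2 centre.

Step 18
Reactants: 26 linear dienone
Product: 27 4a,5-α-epoxide of dienone 26 (oxirane oxygen anti to the 8a-methyl)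
Conditions: mCPBA, NaHCO3, CH2Cl2, 0 °C
Reagents that add atoms: 3-chloroperbenzoic acid, OOC(=O)c1cccc(Cl)c1
Why: Prilezhaev epoxidation should take the electron-richer tetrasubstituted γ,δ-alkene rather than the α,β-alkene and approach its α face, anti to the axial 8a-methyl on the neighbouring carbon, which sets the C4a–O bond α.

Step 19
Reactants: 27 4a,5-α-epoxy enone
Product: 28 CNP0216929.1 [(4aR,5R,8S,8aS)-8-bromo-3-[(1R,3R)-3-bromo-1,2,2-trimethylcyclopentyl]-4a,5-dihydroxy-5,8a-dimethyl-4a,5,6,7,8,8a-hexahydronaphthalen-2(1H)-one]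
Conditions: HClO4 (dilute aq), THF, 0 °C
Reagents that add atoms: water, O
Why: Acid-catalysed epoxide hydrolysis following the Fürst–Plattner rule, in which water attacks C5 from the β face with inversion (trans-diaxial opening; C5 is the tertiary carbon not deactivated by the enone, whereas a cation at C4a would be conjugated with it), giving the 4a-α,5-β-diol with the C5 methyl equatorial.

**Compound list**
1 | (1R,4S)-camphanic acid [(1R,4S)-4,7,7-trimethyl-3-oxo-2-oxabicyclo[2.2.1]heptane-1-carboxylic acid] | CC1(C)[C@@]2(C(=O)O)CC[C@]1(C)C(=O)O2 | starting material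
2 | dipotassium (1S,3R)-3-hydroxy-1,2,2-trimethylcyclopentane-1,3-dicarboxylate | CC1(C)[C@@](O)(C(=O)[O-])CC[C@]1(C)C(=O)[O-].[K+].[K+] | intermediate
3 | (1S)-1,2,2-trimethyl-3-oxocyclopentane-1-carboxylic acid | CC1(C)C(=O)CC[C@]1(C)C(=O)O | intermediate
4 | methyl (1S)-1,2,2-trimethyl-3-oxocyclopentane-1-carboxylate | CC1(C)C(=O)CC[C@]1(C)C(=O)OC | intermediate
5 | methyl (1S,3S)-3-hydroxy-1,2,2-trimethylcyclopentane-1-carboxylate | CC1(C)[C@@H](O)CC[C@]1(C)C(=O)OC | intermediate
6 | (1S,3S)-3-(hydroxymethyl)-2,2,3-trimethylcyclopentan-1-ol | CC1(C)[C@@H](O)CC[C@]1(C)CO | intermediate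
7 | (1S,3S)-3-hydroxy-1,2,2-trimethylcyclopentane-1-carbaldehyde | CC1(C)[C@@H](O)CC[C@]1(C)C=O | intermediate
8 | (1S,3R)-3-ethynyl-2,2,3-trimethylcyclopentan-1-ol | CC1(C)[C@@H](O)CC[C@]1(C)C#C | intermediate
9 | (1R,3R)-3-bromo-1-ethynyl-1,2,2-trimethylcyclopentane | CC1(C)[C@H](Br)CC[C@]1(C)C#C | intermediate
10 | 2-methylcyclohexane-1,3-dione | CC1C(=O)CCCC1=O | starting material
11 | 2-methyl-2-(prop-2-en-1-yl)cyclohexane-1,3-dione | C=CCC1(C)C(=O)CCCC1=O | intermediate
12 | (2R,3R)-3-hydroxy-2-methyl-2-(prop-2-en-1-yl)cyclohexan-1-one | O=C1CCC[C@@H](O)[C@@]1(C)CC=C | intermediate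
13 | (2S,3S)-3-bromo-2-methyl-2-(prop-2-en-1-yl)cyclohexan-1-one | O=C1CCC[C@H](Br)[C@@]1(C)CC=C | intermediate
14 | lithium (5S,6S)-5-bromo-6-methyl-6-(prop-2-en-1-yl)cyclohex-1-en-1-olate | [Li]OC1=CCC[C@H](Br)[C@@]1(C)CC=C | intermediate
15 | (2S,3S)-3-bromo-2,6-dimethyl-2-(prop-2-en-1-yl)cyclohexan-1-one, C6 epimers | O=C1C(C)CC[C@H](Br)[C@@]1(C)CC=C | intermediate
16 | lithium [(1R,3R)-3-bromo-1,2,2-trimethylcyclopentyl]acetylide | CC1(C)[C@H](Br)CC[C@]1(C)C#C[Li] | intermediate
17 | [(1S,3R)-3-bromo-1,2,2-trimethylcyclopentyl]ethynylcerium dichloride | CC1(C)[C@H](Br)CC[C@]1(C)C#C[Ce](Cl)Cl | intermediate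
18 | (2S,3S)-3-bromo-1-{[(1R,3R)-3-bromo-1,2,2-trimethylcyclopentyl]ethynyl}-2,6-dimethyl-2-(prop-2-en-1-yl)cyclohexan-1-ol, C1/C6 epimers | CC1(C)[C@H](Br)CC[C@]1(C)C#CC1(O)C(C)CC[C@H](Br)[C@@]1(C)CC=C | intermediate
19 | (2E)-1-[(1S,3R)-3-bromo-1,2,2-trimethylcyclopentyl]-2-[(2S,3S)-3-bromo-2,6-dimethyl-2-(prop-2-en-1-yl)cyclohexylidene]ethan-1-one, C6 epimers | CC1(C)[C@H](Br)CC[C@]1(C)C(=O)/C=C1\C(C)CC[C@H](Br)[C@@]1(C)CC=C | intermediate
20 | potassium (1Z)-1-[(1S,3R)-3-bromo-1,2,2-trimethylcyclopentyl]-2-[(5S,6S)-5-bromo-2,6-dimethyl-6-(prop-2-en-1-yl)cyclohex-1-en-1-yl]ethen-1-olate | CC1(C)[C@H](Br)CC[C@]1(C)/C([O-])=C/C1=C(C)CC[C@H](Br)[C@@]1(C)CC=C.[K+] | intermediate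
21 | (1Z)-1-[(1S,3R)-3-bromo-1,2,2-trimethylcyclopentyl]-2-[(5S,6S)-5-bromo-2,6-dimethyl-6-(prop-2-en-1-yl)cyclohex-1-en-1-yl]ethenyl trifluoromethanesulfonate | CC1(C)[C@H](Br)CC[C@]1(C)/C(OS(=O)(=O)C(F)(F)F)=C/C1=C(C)CC[C@H](Br)[C@@]1(C)CC=C | intermediate
22 | (1Z)-1-[(1S,3R)-3-bromo-1,2,2-trimethylcyclopentyl]-2-[(5S,6S)-5-bromo-6-(2,3-dihydroxypropyl)-2,6-dimethylcyclohex-1-en-1-yl]ethenyl trifluoromethanesulfonate | CC1(C)[C@H](Br)CC[C@]1(C)/C(OS(=O)(=O)C(F)(F)F)=C/C1=C(C)CC[C@H](Br)[C@@]1(C)CC(O)CO | intermediate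
23 | (1Z)-1-[(1S,3R)-3-bromo-1,2,2-trimethylcyclopentyl]-2-[(5S,6S)-5-bromo-2,6-dimethyl-6-(2-oxoethyl)cyclohex-1-en-1-yl]ethenyl trifluoromethanesulfonate | CC1(C)[C@H](Br)CC[C@]1(C)/C(OS(=O)(=O)C(F)(F)F)=C/C1=C(C)CC[C@H](Br)[C@@]1(C)CC=O | intermediate
24 | dichloro{(1Z)-1-[(1S,3R)-3-bromo-1,2,2-trimethylcyclopentyl]-2-[(5S,6S)-5-bromo-2,6-dimethyl-6-(2-oxoethyl)cyclohex-1-en-1-yl]ethenyl}chromium | CC1(C)[C@H](Br)CC[C@]1(C)/C([Cr](Cl)Cl)=C/C1=C(C)CC[C@H](Br)[C@@]1(C)CC=O | intermediate
25 | (8S,8aS)-8-bromo-3-[(1R,3R)-3-bromo-1,2,2-trimethylcyclopentyl]-5,8a-dimethyl-1,2,6,7,8,8a-hexahydronaphthalen-2-ol, C2 epimers | CC1(C)[C@H](Br)CC[C@]1(C)C1=CC2=C(C)CC[C@H](Br)[C@@]2(C)CC1O | intermediate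
26 | (8S,8aS)-8-bromo-3-[(1R,3R)-3-bromo-1,2,2-trimethylcyclopentyl]-5,8a-dimethyl-6,7,8,8a-tetrahydronaphthalen-2(1H)-one | CC1(C)[C@H](Br)CC[C@]1(C)C1=CC2=C(C)CC[C@H](Br)[C@@]2(C)CC1=O | intermediate
27 | 4a,5-α-epoxide of 26 (oxirane oxygen anti to the 8a-methyl) | CC1(C)[C@H](Br)CC[C@]1(C)C1=C[C@@]23O[C@@]3(C)CC[C@H](Br)[C@@]2(C)CC1=O | intermediate
28 | CNP0216929.1, (4aR,5R,8S,8aS)-8-bromo-3-[(1R,3R)-3-bromo-1,2,2-trimethylcyclopentyl]-4a,5-dihydroxy-5,8a-dimethyl-4a,5,6,7,8,8a-hexahydronaphthalen-2(1H)-one | CC1(C)[C@H](Br)CC[C@]1(C)C1=C[C@]2(O)[C@](C)(O)CC[C@H](Br)[C@@]2(C)CC1=O | target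

**Step count**
Total step count: 19. Longest linear sequence: 15 steps (steps 1–7 and 12–19).

**Steps most likely to fail**

Step 13. The congested alkynol may fail to engage the oxo-rhenium catalyst, or the tertiary carbinol may dehydrate toward C5 (Rupe-type enyne formation) instead of rearranging. The fallback sets out from 18 and changes the activating group. Alkoxide-directed trans-hydroalumination with NaAlH2(OCH2CH2OMe)2 at 0 °C (hydride to C4, aluminium to C3) and iodinolysis at −78 °C should give the Z iodoalkenyl carbinol F1 with iodine cis to C4a. Acid-catalysed dehydration (TsOH cat., benzene) toward C5, the only carbon with a β-hydrogen, should give the dienyl iodide F2. Lemieux–Johnson cleavage of the allyl group gives the iodo aldehyde F3, which undergoes the same CrCl2/NiCl2 ring closure and rejoins the route at 25.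

Step 7. Substitution at the neopentyl-type secondary carbon may be outrun by E2 elimination or by a Wagner–Meerwein methyl shift. The fallback sets out from 4 and introduces bromine without a substitution. Condensation with hydrazine gives the hydrazone F4, and CuBr2/Et3N in methanol (Barton-type vinyl halide synthesis) gives the vinyl bromide F5. Hydrogen-atom-transfer hydrogenation (Mn(dpm)3 cat., PhSiH3, t-BuOOH), which leaves C–Br bonds intact, saturates the alkene; the C3′ epimers would have to be separated. The epimer with bromine cis to the ester, the bromo ester F6, is reduced with i-Bu2AlH to the bromo alcohol F7, oxidised with Dess–Martin periodinane to the bromo aldehyde F8 and homologated with the Ohira–Bestmann reagent to rejoin the route at 9.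

Step 16. Oxidative addition and transmetallation at the hindered alkenyl triflate may be slow, and the alkenylchromium species may be protonated before it reaches the aldehyde.

Further compounds
F1 | step 13 | (2S,3S)-3-bromo-1-{(Z)-2-[(1S,3R)-3-bromo-1,2,2-trimethylcyclopentyl]-2-iodoethenyl}-2,6-dimethyl-2-(prop-2-en-1-yl)cyclohexan-1-ol, C1/C6 epimers | CC1(C)[C@H](Br)CC[C@]1(C)/C(I)=C/C1(O)C(C)CC[C@H](Br)[C@@]1(C)CC=C
F2 | step 13 | (5S,6S)-5-bromo-1-{(Z)-2-[(1S,3R)-3-bromo-1,2,2-trimethylcyclopentyl]-2-iodoethenyl}-2,6-dimethyl-6-(prop-2-en-1-yl)cyclohex-1-ene | CC1(C)[C@H](Br)CC[C@]1(C)/C(I)=C/C1=C(C)CC[C@H](Br)[C@@]1(C)CC=C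
F3 | step 13 | 2-[(1S,6S)-6-bromo-2-{(Z)-2-[(1S,3R)-3-bromo-1,2,2-trimethylcyclopentyl]-2-iodoethenyl}-1,3-dimethylcyclohex-2-en-1-yl]acetaldehyde | CC1(C)[C@H](Br)CC[C@]1(C)/C(I)=C/C1=C(C)CC[C@H](Br)[C@@]1(C)CC=O
F4 | step 7 | methyl (1S)-3-hydrazinylidene-1,2,2-trimethylcyclopentane-1-carboxylate | CC1(C)C(=NN)CC[C@]1(C)C(=O)OC
F5 | step 7 | methyl (1S)-3-bromo-1,2,2-trimethylcyclopent-3-ene-1-carboxylate | CC1(C)C(Br)=CC[C@]1(C)C(=O)OC
F6 | step 7 | methyl (1S,3R)-3-bromo-1,2,2-trimethylcyclopentane-1-carboxylate | CC1(C)[C@H](Br)CC[C@]1(C)C(=O)OC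
F7 | step 7 | [(1S,3R)-3-bromo-1,2,2-trimethylcyclopentyl]methanol | CC1(C)[C@H](Br)CC[C@]1(C)CO
F8 | step 7 | (1S,3R)-3-bromo-1,2,2-trimethylcyclopentane-1-carbaldehyde | CC1(C)[C@H](Br)CC[C@]1(C)C=O
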